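An easy step first: leave X aside and ask what level of dissolved D the held gas J keeps against the drain to E.

    X + D ⇌ X.D (K1 = 91.0 /M, k1 = 0.364 /M/s)
    X + D ⇌ G (K2 = 100 /M, k2 = 0.171 /M/s)
    J ⇌ D, rate k3*(csat - [D]) (k3 = 0.00866 /s, csat = 20 mM)
    Q ⇌ X.D, rate k4*(cs4 - [X.D]) while solid is left; crystals form when [X.D] > cs4 (cs4 = 29 mM, k4 = 0.150 /s)
    D → E (k5 = 0.00267 /s)
X 0.076 M; J 20 mM (held); time 6.0 h
1. which holds at 6.0 h: what has brought the reaction to rest, or that it has not come to rest (it is still moving / forward and back rates have come level / all of X has reacted)
2. conversion of X at 6.0 h
3. amount of X.D at 6.0 h, in percent of the X charged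
4. amount of G at 6.0 h, in percent of the X charged
- amounts and yields of X.D count Q too
- given per volume of solution although it is solid: Q
- at the start none of D is dissolved
- the reaction counts as stopped when no species that holds the X changes by six tenths of a point or more over the second half of the time
- run time (flask): 6.0 h

**Holding level.** I set the feed from J equal to the drain to E. This gave the holding level of D, the saturation level times the transfer coefficient over the sum of transfer coefficient and drain constant: c(D) = 15.3 mM, a steady state. With both steps from X level at that c(D), I reckoned 1.39 of X.D and 1.53 of G beside each unit of X. So my share for X was 25.5 %.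

**Turning time.** I reckoned that at its top rate the feed brought D equal to the charge of X in 7.31 min. The back step from G, slower than that from X.D, has a time constant of 9.75 min. Both are far shorter than 6.0 h, so I expected a later reading to change nothing in X, X.D and G, with forward and back rates level.

**Turning X.** The shares contain no charge of X, so I expected a smaller charge, all else held, to leave them unmoved. A large enough charge meets the solubility, but I reckoned this flask's dissolved X.D at 27.0 mM, less than 29 mM. I therefore committed to no crystals at rest, conversion 74.5 %, X.D 35.5 % and G 39.0 %.

**The result.** The forecast gave "forward and back rates have come level", 74.5 %, 35.5 % and 39 %, holding that “the relaxation times of minutes to under an hour are far shorter than 6 h”. This flask gave "forward and back rates have come level", 74.5 %, 35.5 % and 39.0 %. Read at 2.5 h it gave conversion 74.5 %, and at 60.0 h 74.5 %, so the longer time left conversion where it was. With half the X, conversion was 74.5 %.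

**What stood.** At 2.81 h this flask made D 1.00 times as fast as it used it up, each step taken net, and its D at 3.00 h, 0.0153 M, lay at the holding level. The relaxation half-life of the step to X.D by that step alone, both ways together, was 0.695 min at 6.00 h, short against 6.0 h.

**Second flask.** In the flask with 0.30 M of X, the shares put dissolved X.D at 106 mM, more than 29 mM, so I held dissolved X.D at the solubility and divided by the constant times the holding level: c(X) = 20.8 mM, which is 6.93 % of that charge, with G at 10.6 %. That flask gave X 6.95 %, G 10.6 % and X.D 82.4 %, of which 72.8 % stood as Q.

Its constants are invented, and the outcome is calculated.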